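The runs come from a simulation from invented constants; scatter was added.

The closed vessel holds the same substrate and reagent charges as the midnight and noon runs and differs from them in catalyst and time, so the question is how far those two trade against each other.

| setting | midnight | noon | flask |
|---|---|---|---|
| substrate | 0.15 M | 0.15 M | 0.15 M |
| reagent | 0.165 M | 0.165 M | 0.165 M |
| free catalyst | 0.15 mM | 0.60 mM | 0.30 mM |
| remark | run made earlier | run made earlier |  |
| time |  |  | 1.5 h |

| run | time / min | target / % | substrate / % |
|---|---|---|---|
| midnight | 3.00 | 3 | 101 |
| midnight | 8.00 | 2 | 99 |
| midnight | 15.0 | 5 | 98 |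
| midnight | 25.0 | 6 | 95 |
| midnight | 30.0 | 6 | 95 |
| midnight | 40.0 | 8 | 90 |
| midnight | 50.0 | 13 | 92 |
| noon | 4.00 | 5 | 98 |
| noon | 6.00 | 6 | 95 |
| noon | 10.0 | 12 | 95 |
| noon | 15.0 | 12 | 86 |
| noon | 25.0 | 19 | 81 |
| noon | 40.0 | 26 | 71 |
| noon | 50.0 | 28 | 67 |

(scatter of a reading: 1.5 percentage points)

- amount of target in the flask at 1.5 h, in percent of the substrate charged
- amount of substrate in the flask at 1.5 h, in percent of the substrate charged
- concentration of released group at 1.5 h, in M

- steps thought possible: substrate + free catalyst -> catalyst intermediate A; catalyst intermediate C <-> free catalyst + target; 2 reagent -> self-condensation product; reagent + catalyst intermediate A -> catalyst intermediate B; catalyst intermediate B <-> released group + catalyst intermediate C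

Does the loss of substrate follow the catalyst? The logarithm of the fraction left, noon over midnight, reads 3.25 at 40.0 min and 4.80 at 50.0 min, either side of the catalyst ratio 4.00. So you can carry 0.900, the dose ratio, catalyst charge times time in a flask over the same product at the last noon reading, with both other charges held as in these runs. Raising the noon fraction left, 67%, to that power leaves 69.7% of the substrate.

How much of the rest can sit on the catalyst? Its charge is 0.200% of the substrate charge, against a scatter of 1.5 percentage points, so you take the target as the remainder, 30.3%, with released group following it, one per turn. Self-condensation runs by the clock, not by the catalyst, and this flask runs 1.80 times as long as that noon reading, so your figure leans high.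

The forecast gave target 29.5%, substrate 70% and released group 0.044 M, noting that late slowing “could take a little off”.

The flask gives target 27.3%, substrate 72.5% and released group 0.0409 M.

    substrate + free catalyst → catalyst intermediate A (k = 1.30 L mol⁻¹ s⁻¹)
    catalyst intermediate C ⇌ free catalyst + target (K = 0.220 M, k = 4.30 s⁻¹)
    2 reagent → self-condensation product (k = 4.90 × 10⁻⁴ L mol⁻¹ s⁻¹)
    reagent + catalyst intermediate A → catalyst intermediate B (k = 0.370 L mol⁻¹ s⁻¹)
    catalyst intermediate B ⇌ released group + catalyst intermediate C (K = 0.0160 M, k = 0.210 s⁻¹)

Set against the noon run, the substrate in this flask behaves as a dose ratio of 0.803, not the reckoned 0.900, with 39% of its reagent charge left at 1.50 h. A neighbouring flask has 0.099 M of reagent, 0.600 of the reagent charge in the runs, with catalyst and time unchanged, so its dose ratio stays 0.900, and the reckoning, taken here beyond the reagent charge it held, again puts substrate at 69.7%. That neighbouring flask holds 79.4% of its substrate charge, which behaves as a dose ratio of 0.576. Its target stands at 20.4%, with catalyst intermediate A, the resting state, at 81.0% of the catalyst charged.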